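## Structural features

The target, (2R,3R)-3,5,7-trihydroxy-2-(4-hydroxy-3-methoxyphenyl)-6-(2-methylbut-3-en-2-yl)chroman-4-one, is a 2,3-trans dihydroflavonol in which benzene ring A (C4a to C8a) is fused to the oxygen heterocycle C (O1, C2, C3, C4) and C2 carries the guaiacyl ring B. Ring A is a phloroglucinol with hydroxyls on C5 and C7, the ring oxygen on C8a, one hydrogen at C8 and, at C6 between the two hydroxyls, a 1,1-dimethylallyl group whose quaternary carbon is bonded directly to the ring. The stereocentres C2 and C3 are neighbours, both R, with the aryl group and the hydroxyl trans and equatorial. Several features are fragile: C2 is benzylic, bound to O1 and para-related to a phenol, so ring C can open through a quinone methide under base or by β-elimination from a C3 enolate; the α-hydroxy ketone can epimerise at C3; the terminal vinyl group forbids hydrogenolysis and invites acid-catalysed addition of the flanking phenols. The real difficulty is twofold: the quaternary carbon must sit at C6 and not C8, which amounts to deciding which of the two oxygens ortho to the carbonyl becomes O1, and C2 must be set absolutely although chalcone–flavanone closures are reversible. The key step uses the fact that C2 is a benzylic carbon attached to O1: in an aryl benzyl ether its C–H bonds are activated by the oxygen and by ring B, so a carbenoid at C3 can insert into one of them and form the C2–C3 bond, ring C and the C2 stereocentre together.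

## Logic of the disconnections

17 ⇒ 16. The three aryl O–Si bonds are cut. The phenols must be masked during carbenoid, enolate and oxidant chemistry. Nothing is gained in skeleton, but one group type is removed in a single operation. The forward step must stay non-basic, because a free phenoxide para to C2 opens ring C.

16 ⇒ 13. The C3–O bond is cut (α-hydroxy ketone to ketone by way of its enol silane). This removes one stereocentre and lets C2 direct the oxidant to the opposite face. The forward step needs enolisation without expulsion of O1, and an oxidant that prefers the enol double bond to the vinyl group.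

13 ⇒ 12. The C2–C3 bond is cut, opening ring C to an aryl benzyl ether with a diazoacetyl group. Ring C and C2 disappear together, and 12 is achiral. The oxygen that becomes O1 is fixed beforehand by the position of the benzyl group, so the 6- versus 8-substitution question of chalcone closures does not arise. The forward step needs a catalyst that selects C–H insertion over reaction at the ether oxygen and distinguishes the two benzylic hydrogens.

12 ⇒ 10. The C=N2 unit is cut, leaving a methyl ketone. A route through a 2,6-dioxygenated benzoate, its hydrolysis, an acid chloride and a hazardous diazoalkane was rejected: the hindered ester would have to be hydrolysed in the presence of base-labile aryl silyl ethers, and acid chloride formation endangers the electron-rich benzylic ether. The gain is that the whole acyl carbon skeleton is already present in 4. The forward step needs enolisation of a hindered ketone without disturbing the neighbouring silyl ether.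

10 ⇒ 9. Two aryl O–Si bonds are cut. Silyl ethers are used because they have no C–H bond α to oxygen and are poor donors toward a carbenoid. The forward step must silylate a hydroxyl that is chelated and flanked by the acetyl group and the quaternary carbon.

9 ⇒ 7. The ring C6–C(quaternary) bond is cut with allylic transposition (ortho-allylphenol to aryl allyl ether). The crowded quaternary carbon is traced back to a primary ether. The forward rearrangement must choose between the two free ortho carbons. For that reason the benzyl ether is placed before the rearrangement: the one remaining hydroxyl is then necessarily chelated to the ketone and marks the ortho carbon that should receive the allyl unit. Etherification after the rearrangement would have to discriminate three hydroxyls, the most acidic of which (para to the ketone) is the wrong one.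

7 ⇒ 6 + 3. The O1–CH2 bond is cut. This is the convergent union with the ring B fragment, whose benzylic carbon is the future C2. The forward step must mono-etherify a symmetric diol under neutral conditions that spare the aryl silyl ether.

6 ⇒ 4 + 5. The allyl O–C bond is cut. The forward step must etherify only the hydroxyl para to the acetyl group and avoid C-alkylation of the phloroglucinol ring.

3 ⇒ 2 ⇒ 1. One C–H bond (alcohol to aldehyde) and one O–Si bond are cut. Both forward steps are routine.

## Other disconnections considered

Alternative 1: The cut lies inside the C6 side chain: the bonds from the benzylic quaternary carbon to one methyl group and to the vinyl group, the ring–carbon bond being kept from an aryl ketone. Forward, the O-Boc ketone A2 takes up a methyl Grignard reagent; the alkoxide removes the Boc group from the neighbouring phenolic oxygen, the carbonate leaves, and the resulting ortho-quinone methide A3 is captured 1,4 by a vinyl Grignard reagent to give phenol A1. In its favour: the position of the side chain is fixed by the carbonyl group, so there is no regiochemical question. This is better than the chosen plan, where step 5 rests on a chelation bias. The cascade runs at low temperature instead of 180 °C, also better, and ring A emerges with three differentiated oxygens, at least equal. Against it here: A3 carries two alkyl groups on its exocyclic carbon and can be deprotonated by the Grignard reagent instead of adding it. The acetyl group of 4 is consumed to make the side chain, so C4 and all of ring C must be built afterwards (ortho-acylation of A1 at C4a, aldol condensation, unmasking, oxa-Michael closure), and that closure is reversible and gives racemic C2 unless a separate asymmetric step is added. Comparison: on structure, it settles the ring A pattern with certainty but contributes nothing to ring C or either stereocentre, whereas the chosen plan fixes ring C, the identity of O1 and C2 in one step. On mechanism, it is a stoichiometric anionic cascade with predictable bond formation, at least the equal of a carbenoid insertion in chemoselectivity, but without stereocontrol. On step economy, A2 needs about four steps from 4 and about seven more would follow A1, which is longer than the chosen route.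

Alternative 2: The cut is through ring A itself (C5–C6 and C7–C8, with C4a–C5 closed by electrocyclisation). Forward, the cyclobutenone A5 opens thermally and combines with the siloxyalkyne A6 through cycloaddition, ring opening and six-electron electrocyclisation to give phenol A4 after tautomerisation. In its favour: the quaternary carbon arrives on the alkyne, so no bond to a crowded arene position has to be made and the substitution pattern follows from the polarity of the components. On regiochemical certainty this is better than the chosen plan. The three oxygens come out differentiated, equal or better, and the step is convergent. Against it here: A5 and A6 are not commercial and each needs several steps. The tertiary substituent sits on the alkyne carbon that must bond to the ketene carbon and should slow the cycloaddition. After A4 the same tasks remain as in alternative 1: acylation at C4a, ring C and both stereocentres. Comparison: on structure, it is the most thorough answer to the ring A problem and no answer to ring C. On mechanism, it is a thermal pericyclic cascade with no catalyst and no stereochemistry at stake, against a catalyst-controlled insertion. On step economy, it is the longest of the four plans.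

Alternative 3: The cut is the C4a–C8a bond of ring A, leading back to the open-chain triketo ester A8 that already carries the cinnamoyl unit. Forward, a magnesium alkoxide holds A8 as a chelated polyenolate; the methylene between two ketones (future C4a) attacks the ester carbonyl (future C8a), the alkoxide leaves and enolisation gives chalcone A7. In its favour: all carbons of the target are in place after one ring closure, ring A needs no protecting groups, and the side chain is unambiguously on the carbon between two carbonyls. On step count to the full carbon skeleton and on freedom from diazo and silyl chemistry this is better than the chosen plan. Against it here: A8 has a tertiary carbon bearing a quaternary substituent between two ketones, which is hard to assemble and prone to retro-Claisen cleavage. Polyketones of this kind can divert to pyrones and aldol products, and the enone is a Michael acceptor for its own enolates. A7 has two different ortho hydroxyls: closure through the one next to the side chain gives the 8-substituted skeleton, closure through the other the desired 6-substituted one, and the closure is reversible and racemic. Comparison: on structure, it builds ring A and the three-carbon bridge at once but leaves open the choice of O1 and both stereocentres, the very points the chosen plan fixes. On mechanism, it is a thermodynamically driven, template-controlled condensation against a kinetically controlled catalytic insertion. On step economy, it is potentially the shortest to A7, but the advantage is expected to be lost in protection, isomer separation and the asymmetric steps that follow.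

Key step: step 8

Abbreviations: TBS = tert-butyldimethylsilyl; Ar = 4-[(tert-butyldimethylsilyl)oxy]-3-methoxyphenyl.

Dirhodium tetrakis[N-phthaloyl-tert-leucinate], Rh2(PTTL)4, is used in step 8 as the enantiomer that delivers the 2S configuration.

## Route

Step 1
Reactants: 1 vanillin
Product: 2 4-[(tert-butyldimethylsilyl)oxy]-3-methoxybenzaldehyde
Conditions: TBSCl, imidazole, DMF, 0 °C to rt
Reagents that add atoms: tert-butyldimethylsilyl chloride, CC(C)(C)[Si](C)(C)Cl
Why: Standard silylation of an unhindered phenol; the silyl ether has no C–H bond α to oxygen and comes off with the others at the end.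

Step 2
Reactants: 2 4-[(tert-butyldimethylsilyl)oxy]-3-methoxybenzaldehyde
Product: 3 {4-[(tert-butyldimethylsilyl)oxy]-3-methoxyphenyl}methanol
Conditions: NaBH4, THF/MeOH, 0 °C
Reagents that add atoms: none
Why: Hydride reduction of an aryl aldehyde; a short, cold borohydride treatment should leave the aryl silyl ether intact.

Step 3
Reactants: 4 1-(2,4,6-trihydroxyphenyl)ethanone (dried); 5 3-methylbut-2-en-1-ol
Product: 6 1-[2,6-dihydroxy-4-(3-methylbut-2-enyloxy)phenyl]ethanone
Conditions: PPh3, DIAD, THF, 0 °C to rt
Reagents that add atoms: none
Why: Mitsunobu etherification; the alkoxyphosphonium ion of 5 should be attacked by the most acidic phenol, the 4-OH para to the acetyl group, while the ortho hydroxyls are engaged with the carbonyl. No free phenoxide is present, so C-alkylation of the ring is avoided.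

Step 4
Reactants: 6 1-[2,6-dihydroxy-4-(3-methylbut-2-enyloxy)phenyl]ethanone; 3 {4-[(tert-butyldimethylsilyl)oxy]-3-methoxyphenyl}methanol
Product: 7 1-[2-(Ar-methoxy)-6-hydroxy-4-(3-methylbut-2-enyloxy)phenyl]ethanone
Conditions: PPh3, DIAD, THF, 0 °C to rt
Reagents that add atoms: none
Why: Second Mitsunobu etherification; the two ortho hydroxyls of 6 are equivalent, and the one that remains is locked in the hydrogen bond to the ketone, which should stop the reaction at the mono-ether. The neutral medium spares the aryl silyl ether of 3.

Step 5
Reactants: 7 1-[2-(Ar-methoxy)-6-hydroxy-4-(3-methylbut-2-enyloxy)phenyl]ethanone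
Product: 9 1-[6-(Ar-methoxy)-2,4-dihydroxy-3-(2-methylbut-3-en-2-yl)phenyl]ethanone, via ortho-dienone 8 (not isolated)
Conditions: PhNEt2, 180 °C, Ar, stopped when 7 is consumed
Reagents that add atoms: none
Why: Aromatic Claisen rearrangement; the [3,3] shift joins the dimethyl-substituted allyl terminus to ring carbon C3 to give dienone 8, which enolises to 9. The chelate between the 2-OH and the ketone gives the C3–C4 bond double-bond character and should direct the shift to C3, the known bias of 2-hydroxy-4-allyloxyaryl ketones. The para position is blocked by the acetyl group and the basic solvent suppresses acid-catalysed ring closure onto the new alkene.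

Step 6
Reactants: 9 1-[6-(Ar-methoxy)-2,4-dihydroxy-3-(2-methylbut-3-en-2-yl)phenyl]ethanone
Product: 10 1-[6-(Ar-methoxy)-2,4-bis[(tert-butyldimethylsilyl)oxy]-3-(2-methylbut-3-en-2-yl)phenyl]ethanone
Conditions: TBSOTf, 2,6-lutidine, CH2Cl2, −78 °C to rt
Reagents that add atoms: tert-butyldimethylsilyl trifluoromethanesulfonate, CC(C)(C)[Si](C)(C)OS(=O)(=O)C(F)(F)F
Why: Phenol silylation with a silyl triflate, needed because the 2-OH is chelated and flanked by the acetyl group and the quaternary carbon. Lutidine buffers triflic acid so the benzylic ether should survive, and any silyl enol ether of the ketone is hydrolysed on work-up.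

Step 7
Reactants: 10 1-[6-(Ar-methoxy)-2,4-bis[(tert-butyldimethylsilyl)oxy]-3-(2-methylbut-3-en-2-yl)phenyl]ethanone
Product: 12 2-diazo-1-[6-(Ar-methoxy)-2,4-bis[(tert-butyldimethylsilyl)oxy]-3-(2-methylbut-3-en-2-yl)phenyl]ethanone, via trifluoroacetyl diketone 11 (not isolated)
Conditions: LiN(SiMe3)2, THF, −78 °C; CF3CO2CH2CF3; aq. NH4Cl; then p-ABSA, Et3N, H2O (1 equiv), MeCN, rt
Reagents that add atoms: 4-acetamidobenzenesulfonyl azide, CC(=O)Nc1ccc(cc1)S(=O)(=O)N=[N+]=[N-]
Why: Detrifluoroacetylative (Regitz-type) diazo transfer; the kinetic enolate of the methyl ketone is C-acylated to 11, whose activated methylene takes the diazo group from the sulfonyl azide while the trifluoroacetyl group passes to the sulfonamide nitrogen. No ester hydrolysis, acid chloride or diazoalkane is needed.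

Step 8
Reactants: 12 2-diazo-1-[6-(Ar-methoxy)-2,4-bis[(tert-butyldimethylsilyl)oxy]-3-(2-methylbut-3-en-2-yl)phenyl]ethanone
Product: 13 (2S)-5,7-bis[(tert-butyldimethylsilyl)oxy]-2-Ar-6-(2-methylbut-3-en-2-yl)-2,3-dihydro-4H-chromen-4-one
Conditions: Rh2(PTTL)4 (2 mol %, the enantiomer that gives 2S), 4 Å molecular sieves, toluene, 0 °C, slow addition of 12
Reagents that add atoms: none
Why: The divalent-rhodium dimer attacks the diazo carbon, dinitrogen leaves and an electrophilic rhodium carbenoid stands at C3. In a concerted but asynchronous three-centre transition state one benzylic hydrogen of the O1–CH2–Ar group moves to C3 with hydride character while the C2–C3 bond forms and the catalyst is released. The closest known reaction type is the chiral dirhodium carboxylate-catalysed intramolecular C–H insertion of ortho-alkoxyaryl diazoketones next to the ether oxygen, which gives 2-substituted chroman-4-ones. Ring C closes as a 1,6-insertion through a six-membered array (C3, C4, C4a, C8a, O1, C2); the 1,5-position is the oxygen itself, so no smaller ring with an activated C–H bond is available. The C2 stereocentre is set by the catalyst alone: 12 has no stereocentre, and the phthalimido walls of the tert-leucinate ligands are expected to distinguish the two enantiotopic benzylic hydrogens. The step needs insertion to win over oxonium ylide formation at O1 with [1,2]-benzyl (Stevens) shift, attack on the silyl ether oxygens, the vinyl group or ring B, and carbenoid dimerisation. The substrate helps in four ways: the benzylic C–H bond is activated by both O1 and the para-siloxyaryl ring; the O1 lone pair is delocalised into the acyl-bearing ring and is a weak donor; the silyl ethers are shielded and have no α C–H bond; and the vinyl group is out of reach. Slow addition keeps the carbenoid concentration low.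

Step 9
Reactants: 13 (2S)-5,7-bis[(tert-butyldimethylsilyl)oxy]-2-Ar-6-(2-methylbut-3-en-2-yl)-2,3-dihydro-4H-chromen-4-one
Product: 16 (2R,3R)-5,7-bis[(tert-butyldimethylsilyl)oxy]-2-Ar-3-hydroxy-6-(2-methylbut-3-en-2-yl)-2,3-dihydro-4H-chromen-4-one, via enol silane 14 (not isolated), via siloxy epoxide 15 (not isolated)
Conditions: LiN(iPr)2, Me3SiCl, THF, −78 °C; then DMDO, acetone/CH2Cl2, −78 to −20 °C; citric acid, MeOH/H2O, 0 °C
Reagents that add atoms: dimethyldioxirane, CC1(C)OO1
Why: Rubottom-type oxidation; the enolate is trapped as it forms to give 14 before O1 can be expelled. The dioxirane should epoxidise the electron-rich enol double bond, far faster than the hindered vinyl group, on the face opposite to the 2-aryl group to give 15. Acidic work-up opens 15 to the 3-hydroxy ketone with C3 (R), trans to the aryl group, which is also the more stable diequatorial isomer.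

Step 10
Reactants: 16 (2R,3R)-5,7-bis[(tert-butyldimethylsilyl)oxy]-2-Ar-3-hydroxy-6-(2-methylbut-3-en-2-yl)-2,3-dihydro-4H-chromen-4-one
Product: 17 (2R,3R)-3,5,7-trihydroxy-2-(4-hydroxy-3-methoxyphenyl)-6-(2-methylbut-3-en-2-yl)-2,3-dihydro-4H-chromen-4-one
Conditions: Bu4NF, AcOH (1:1), THF, 0 °C to rt
Reagents that add atoms: none
Why: Fluoride cleavage of three aryl silyl ethers. Acetic acid keeps the phenols protonated, so neither quinone methide opening at C2 nor enolisation at C3 should scramble the stereocentres, and the medium is too weakly acidic to add a phenol across the vinyl group.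

## Compound list

1 | vanillin (4-hydroxy-3-methoxybenzaldehyde) | COc1cc(C=O)ccc1O | starting material
2 | 4-[(tert-butyldimethylsilyl)oxy]-3-methoxybenzaldehyde | COc1cc(C=O)ccc1O[Si](C)(C)C(C)(C)C | intermediate
3 | {4-[(tert-butyldimethylsilyl)oxy]-3-methoxyphenyl}methanol | COc1cc(CO)ccc1O[Si](C)(C)C(C)(C)C | intermediate
4 | 1-(2,4,6-trihydroxyphenyl)ethanone | CC(=O)c1c(O)cc(O)cc1O | starting material
5 | 3-methylbut-2-en-1-ol | CC(C)=CCO | starting material
6 | 1-[2,6-dihydroxy-4-(3-methylbut-2-enyloxy)phenyl]ethanone | CC(=O)c1c(O)cc(OCC=C(C)C)cc1O | intermediate
7 | 1-[2-(Ar-methoxy)-6-hydroxy-4-(3-methylbut-2-enyloxy)phenyl]ethanone | CC(=O)c1c(O)cc(OCC=C(C)C)cc1OCc1ccc(O[Si](C)(C)C(C)(C)C)c(OC)c1 | intermediate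
8 | 4-acetyl-5-(Ar-methoxy)-3-hydroxy-2-(2-methylbut-3-en-2-yl)cyclohexa-3,5-dien-1-one (racemic, transient in step 5) | CC(=O)C1=C(O)C(C(C)(C)C=C)C(=O)C=C1OCc1ccc(O[Si](C)(C)C(C)(C)C)c(OC)c1 | intermediate
9 | 1-[6-(Ar-methoxy)-2,4-dihydroxy-3-(2-methylbut-3-en-2-yl)phenyl]ethanone | CC(=O)c1c(O)c(C(C)(C)C=C)c(O)cc1OCc1ccc(O[Si](C)(C)C(C)(C)C)c(OC)c1 | intermediate
10 | 1-[6-(Ar-methoxy)-2,4-bis[(tert-butyldimethylsilyl)oxy]-3-(2-methylbut-3-en-2-yl)phenyl]ethanone | CC(=O)c1c(O[Si](C)(C)C(C)(C)C)c(C(C)(C)C=C)c(O[Si](C)(C)C(C)(C)C)cc1OCc1ccc(O[Si](C)(C)C(C)(C)C)c(OC)c1 | intermediate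
11 | 1-[aryl group as in 10]-4,4,4-trifluorobutane-1,3-dione (formed and consumed in step 7) | O=C(CC(=O)C(F)(F)F)c1c(O[Si](C)(C)C(C)(C)C)c(C(C)(C)C=C)c(O[Si](C)(C)C(C)(C)C)cc1OCc1ccc(O[Si](C)(C)C(C)(C)C)c(OC)c1 | intermediate
12 | 2-diazo-1-[6-(Ar-methoxy)-2,4-bis[(tert-butyldimethylsilyl)oxy]-3-(2-methylbut-3-en-2-yl)phenyl]ethanone | C=CC(C)(C)c1c(O[Si](C)(C)C(C)(C)C)cc(OCc2ccc(O[Si](C)(C)C(C)(C)C)c(OC)c2)c(C(=O)C=[N+]=[N-])c1O[Si](C)(C)C(C)(C)C | intermediate
13 | (2S)-5,7-bis[(tert-butyldimethylsilyl)oxy]-2-Ar-6-(2-methylbut-3-en-2-yl)-2,3-dihydro-4H-chromen-4-one | C=CC(C)(C)c1c(O[Si](C)(C)C(C)(C)C)cc2c(c1O[Si](C)(C)C(C)(C)C)C(=O)C[C@@H](c1ccc(O[Si](C)(C)C(C)(C)C)c(OC)c1)O2 | intermediate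
14 | (2S)-5,7-bis[(tert-butyldimethylsilyl)oxy]-2-Ar-6-(2-methylbut-3-en-2-yl)-4-[(trimethylsilyl)oxy]-2H-chromene (formed and consumed in step 9) | C=CC(C)(C)c1c(O[Si](C)(C)C(C)(C)C)cc2c(c1O[Si](C)(C)C(C)(C)C)C(O[Si](C)(C)C)=C[C@@H](c1ccc(O[Si](C)(C)C(C)(C)C)c(OC)c1)O2 | intermediate
15 | 3,4-epoxide of 14, epoxide oxygen on the face opposite to the 2-aryl group, trimethylsilyloxy group on C4 (formed and consumed in step 9) | C=CC(C)(C)c1c(O[Si](C)(C)C(C)(C)C)cc2c(c1O[Si](C)(C)C(C)(C)C)[C@]3(O[Si](C)(C)C)O[C@@H]3[C@@H](c1ccc(O[Si](C)(C)C(C)(C)C)c(OC)c1)O2 | intermediate
16 | (2R,3R)-5,7-bis[(tert-butyldimethylsilyl)oxy]-2-Ar-3-hydroxy-6-(2-methylbut-3-en-2-yl)-2,3-dihydro-4H-chromen-4-one | C=CC(C)(C)c1c(O[Si](C)(C)C(C)(C)C)cc2c(c1O[Si](C)(C)C(C)(C)C)C(=O)[C@H](O)[C@@H](c1ccc(O[Si](C)(C)C(C)(C)C)c(OC)c1)O2 | intermediate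
17 | (2R,3R)-3,5,7-trihydroxy-2-(4-hydroxy-3-methoxyphenyl)-6-(2-methylbut-3-en-2-yl)-2,3-dihydro-4H-chromen-4-one | C=CC(C)(C)c1c(O)cc2c(c1O)C(=O)[C@H](O)[C@@H](c1ccc(O)c(OC)c1)O2 | target

## Step count and least certain steps

Total: 10 steps. Longest linear sequence: 9 steps (1, 2, 4, 5, 6, 7, 8, 9, 10, from compound 1); 8 steps from compound 4.

Step 8 (key step). The most likely failure is attack of the carbenoid on the O1 lone pair followed by [1,2]-migration of the electron-rich benzyl group, or poor discrimination between the two benzylic hydrogens. The cause is that the group that activates the C–H bond is also a good migrating group, and a terminal diazoketone gives a reactive carbenoid. The fallback uses no carbenoid and forms the C2–aryl bond instead. It sets out from 10: oxidative removal of the siloxybenzyl group (DDQ, CH2Cl2/pH 7 buffer) should give the phenol ketone F1. Condensation with N,N-dimethylformamide dimethyl acetal should give the enaminone F2, which closes with loss of dimethylamine in warm AcOH to the chromone F3. Enantioselective conjugate addition of {4-[(tert-butyldimethylsilyl)oxy]-3-methoxyphenyl}boronic acid to F3 with Pd(OCOCF3)2 and a chiral pyridine–oxazoline ligand (a known way from chromones to flavanones; the ligand enantiomer that gives 2S is used) returns to the route at 13.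

Step 5. The most likely failure is migration of the allyl unit to C5, next to the benzyloxy group, in competition with C3, or thermal follow-up reactions (ring closure of the new ortho-hydroxy side chain, abnormal rearrangement on prolonged heating). The cause is that regiocontrol rests only on the bias from the chelate ring, and the product carries free phenols beside the alkene. The fallback rearranges before the benzyl group is in place. It sets out from 6: heating should give the only possible ortho product, the triol ketone F4. TBSCl/imidazole should silylate the most acidic, non-chelated 4-OH to give the mono-silyl ether F5. Mitsunobu coupling with 3 should go to the ortho hydroxyl remote from the quaternary carbon to give the benzyl ether F6, and TBSOTf/2,6-lutidine then silylates the last hydroxyl and returns to the route at 10.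

Step 6. The most likely failure is incomplete silylation of the 2-OH, which is chelated and flanked by the acetyl group and the quaternary carbon, or ionisation of the benzylic ether by the silyl triflate. The fallback forms that O–Si bond before the quaternary carbon exists. It sets out from 6: bis-silylation (TBSCl, imidazole, DMF) should give the bis-silyl prenyl ether F7. Claisen rearrangement (PhNEt2, 180 °C; one ortho product by symmetry) should give the phenol F8, and silylation of its 4-OH gives the tris-silyl ketone F9. One equivalent of Bu4NF/AcOH at low temperature is expected to remove the most exposed silyl group, the one ortho to the acetyl group and remote from the quaternary carbon, to give the phenol ketone F1 already described under step 8; this selectivity is the weak point of the detour. Mitsunobu coupling of F1 with 3 returns to the route at 10.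

Step 7. The most likely failure is migration of the neighbouring aryl silyl group to the enolate oxygen during enolisation, or loss of the silyl ether para to the ketone in the aqueous amine medium of the diazo transfer. The cause is that aryl silyl ethers ortho or para to an acyl group are activated toward nucleophiles. The fallback sets out from 10: the enolate is trapped as it forms (LiN(SiMe3)2 with Me3SiCl present, −78 °C) to give the enol silane F10. N-Bromosuccinimide should give the bromoketone F11, and N,N'-ditosylhydrazine with DBU in THF (a known conversion of bromoacetyl into diazoacetyl compounds) returns to the route at 12.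

Step 9. The most likely failure is β-elimination of the O1 aryloxide from the lithium enolate, opening ring C to a chalcone and eroding the C2 configuration on re-closure, or oxidation of the vinyl group by excess oxidant. The fallback changes how the enol derivative is made, not the oxidation. It sets out from 13: soft enolisation (Me3SiOTf, Et3N, CH2Cl2, −20 °C; O-silylation followed by deprotonation) forms the enol silane without any enolate anion and returns to the route at 14. No new compound is made (F0).

## Further compounds

F1 | step 8 | 1-[2,4-bis[(tert-butyldimethylsilyl)oxy]-6-hydroxy-3-(2-methylbut-3-en-2-yl)phenyl]ethanone | CC(=O)c1c(O[Si](C)(C)C(C)(C)C)c(C(C)(C)C=C)c(O[Si](C)(C)C(C)(C)C)cc1O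
F2 | step 8 | (E)-1-[2,4-bis[(tert-butyldimethylsilyl)oxy]-6-hydroxy-3-(2-methylbut-3-en-2-yl)phenyl]-3-(dimethylamino)prop-2-en-1-one | CN(C)/C=C/C(=O)c1c(O[Si](C)(C)C(C)(C)C)c(C(C)(C)C=C)c(O[Si](C)(C)C(C)(C)C)cc1O
F3 | step 8 | 5,7-bis[(tert-butyldimethylsilyl)oxy]-6-(2-methylbut-3-en-2-yl)-4H-chromen-4-one | C=CC(C)(C)c1c(O[Si](C)(C)C(C)(C)C)cc2occc(=O)c2c1O[Si](C)(C)C(C)(C)C
F4 | step 5 | 1-[2,4,6-trihydroxy-3-(2-methylbut-3-en-2-yl)phenyl]ethanone | CC(=O)c1c(O)cc(O)c(C(C)(C)C=C)c1O
F5 | step 5 | 1-{4-[(tert-butyldimethylsilyl)oxy]-2,6-dihydroxy-3-(2-methylbut-3-en-2-yl)phenyl}ethanone | CC(=O)c1c(O)cc(O[Si](C)(C)C(C)(C)C)c(C(C)(C)C=C)c1O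
F6 | step 5 | 1-{6-(Ar-methoxy)-4-[(tert-butyldimethylsilyl)oxy]-2-hydroxy-3-(2-methylbut-3-en-2-yl)phenyl}ethanone | CC(=O)c1c(O)c(C(C)(C)C=C)c(O[Si](C)(C)C(C)(C)C)cc1OCc1ccc(O[Si](C)(C)C(C)(C)C)c(OC)c1
F7 | step 6 | 1-[2,6-bis[(tert-butyldimethylsilyl)oxy]-4-(3-methylbut-2-enyloxy)phenyl]ethanone | CC(=O)c1c(O[Si](C)(C)C(C)(C)C)cc(OCC=C(C)C)cc1O[Si](C)(C)C(C)(C)C
F8 | step 6 | 1-[2,6-bis[(tert-butyldimethylsilyl)oxy]-4-hydroxy-3-(2-methylbut-3-en-2-yl)phenyl]ethanone | CC(=O)c1c(O[Si](C)(C)C(C)(C)C)cc(O)c(C(C)(C)C=C)c1O[Si](C)(C)C(C)(C)C
F9 | step 6 | 1-[2,4,6-tris[(tert-butyldimethylsilyl)oxy]-3-(2-methylbut-3-en-2-yl)phenyl]ethanone | CC(=O)c1c(O[Si](C)(C)C(C)(C)C)cc(O[Si](C)(C)C(C)(C)C)c(C(C)(C)C=C)c1O[Si](C)(C)C(C)(C)C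
F10 | step 7 | trimethylsilyl enol ether of 10: {1-[aryl group as in 10]ethenyl}oxy-trimethylsilane | C=C(O[Si](C)(C)C)c1c(O[Si](C)(C)C(C)(C)C)c(C(C)(C)C=C)c(O[Si](C)(C)C(C)(C)C)cc1OCc1ccc(O[Si](C)(C)C(C)(C)C)c(OC)c1
F11 | step 7 | 2-bromo-1-[aryl group as in 10]ethanone | O=C(CBr)c1c(O[Si](C)(C)C(C)(C)C)c(C(C)(C)C=C)c(O[Si](C)(C)C(C)(C)C)cc1OCc1ccc(O[Si](C)(C)C(C)(C)C)c(OC)c1
F0 | step 9 | none | none
A1 | alternative 1 | 2-(1,1-dimethylallyl)-5-[(4-methoxybenzyl)oxy]-3-(methoxymethoxy)phenol | C=CC(C)(C)c1c(O)cc(OCc2ccc(OC)cc2)cc1OCOC
A2 | alternative 1 | tert-butyl {2-acetyl-5-[(4-methoxybenzyl)oxy]-3-(methoxymethoxy)phenyl} carbonate | CC(=O)c1c(OC(=O)OC(C)(C)C)cc(OCc2ccc(OC)cc2)cc1OCOC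
A3 | alternative 1 | 4-[(4-methoxybenzyl)oxy]-2-(methoxymethoxy)-6-(propan-2-ylidene)cyclohexa-2,4-dien-1-one (ortho-quinone methide) | CC(C)=C1C(=O)C=C(OCc2ccc(OC)cc2)C=C1OCOC
A4 | alternative 2 | 2-(1,1-dimethylallyl)-5-[(4-methoxybenzyl)oxy]-3-(triisopropylsilyloxy)phenol | C=CC(C)(C)c1c(O)cc(OCc2ccc(OC)cc2)cc1O[Si](C(C)C)(C(C)C)C(C)C
A5 | alternative 2 | 3-[(4-methoxybenzyl)oxy]cyclobut-2-en-1-one | O=C1C=C(OCc2ccc(OC)cc2)C1
A6 | alternative 2 | [(3,3-dimethylpent-4-en-1-yn-1-yl)oxy]triisopropylsilane | C=CC(C)(C)C#CO[Si](C(C)C)(C(C)C)C(C)C
A7 | alternative 3 | 2',4',6'-trihydroxy-3'-(1,1-dimethylallyl)-3-methoxy-4-(methoxymethoxy)chalcone | C=CC(C)(C)c1c(O)cc(O)c(C(=O)/C=C/c2ccc(OCOC)c(OC)c2)c1O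
A8 | alternative 3 | methyl (E)-9-[3-methoxy-4-(methoxymethoxy)phenyl]-4-(2-methylbut-3-en-2-yl)-3,5,7-trioxonon-8-enoate | COC(=O)CC(=O)C(C(C)(C)C=C)C(=O)CC(=O)/C=C/c1ccc(OCOC)c(OC)c1
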